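The synthesis rests on disconnecting the C2–C3 bond of ring C. C2 is a benzylic carbon bonded to O1 and to ring B, so in a ring A aryl ether of the ring B benzyl alcohol it carries two enantiotopic, doubly activated hydrogens. A rhodium carbene generated at C3 from an ortho diazoacetyl group inserts into one of them under a chiral dirhodium tetracarboxylate. This single operation forms C2–C3, closes ring C and sets the only stereocentre as 2S. The precursor is a pentasubstituted ring A diazomethyl ketone carrying the geranyl chain, the ring B benzyl ether at O1 and silyl ethers on all three remaining phenols, so one buffered fluoride treatment then releases the target.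

Key step: step 8

Assumption: the PTTL catalyst is taken as the enantiomer that delivers the 2S product; the sense of induction is to be confirmed on the first run.

Throughout, geranyl = (2E)-3,7-dimethylocta-2,6-dien-1-yl.

Step 1
Reactants: 1 isovanillin (3-hydroxy-4-methoxybenzaldehyde)
Product: 2 3-(tert-butyldimethylsilyloxy)-4-methoxybenzaldehyde
Conditions: TBSCl (1.1 equiv), imidazole (2 equiv), DMF, rt
Reagents that add atoms: tert-butyldimethylsilyl chloride, CC(C)(C)[Si](C)(C)Cl
Why: Imidazole-promoted O-silylation of the phenol is fast and leaves the aldehyde untouched, masking the only acidic site of ring B before the carbene step.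

Step 2
Reactants: 2 3-(tert-butyldimethylsilyloxy)-4-methoxybenzaldehyde
Product: 3 [3-(tert-butyldimethylsilyloxy)-4-methoxyphenyl]methanol
Conditions: NaBH4, MeOH, 0 °C
Reagents that add atoms: none
Why: Borohydride reduction of the aromatic aldehyde to the benzylic alcohol is chemoselective, and the aryl silyl ether should survive the short exposure at 0 °C.

Step 3
Reactants: 4 2',4',6'-trihydroxyacetophenone; 5 geranyl bromide
Product: 6 3'-geranyl-2',4',6'-trihydroxyacetophenone
Conditions: DBU (1.1 equiv), THF, 0 °C to rt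
Reagents that add atoms: none
Why: C-alkylation of the ambident phloroglucinol-type phenoxide by SN2 displacement at the primary allylic bromide keeps the E alkene, and because both free ring positions of 4 are equivalent only one mono-C-geranyl isomer can form, O-alkylated and doubly alkylated by-products being removed by chromatography.

Step 4
Reactants: 6 3'-geranyl-2',4',6'-trihydroxyacetophenone
Product: 7 1-{3-geranyl-2,6-dihydroxy-4-(triisopropylsilyloxy)phenyl}ethanone
Conditions: TIPSCl (1.05 equiv), imidazole (2.2 equiv), DMF, 0 °C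
Reagents that add atoms: triisopropylsilyl chloride, CC(C)[Si](Cl)(C(C)C)C(C)C
Why: The hydroxyl para to the acetyl group is the most acidic and the only one not hydrogen-bonded to the carbonyl, so one equivalent of the bulky silyl chloride should silylate it selectively (imidazole-promoted O-silylation).

Step 5
Reactants: 7 1-{3-geranyl-2,6-dihydroxy-4-(triisopropylsilyloxy)phenyl}ethanone; 3 [3-(tert-butyldimethylsilyloxy)-4-methoxyphenyl]methanol
Product: 8 1-{2-[3-(tert-butyldimethylsilyloxy)-4-methoxybenzyloxy]-5-geranyl-6-hydroxy-4-(triisopropylsilyloxy)phenyl}ethanone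
Conditions: PPh3 (1.2 equiv), DIAD (1.2 equiv), THF, 0 °C to rt
Reagents that add atoms: none
Why: Mitsunobu etherification, in which the phenoxide displaces the benzylic oxyphosphonium ion at the hydroxyl next to the ring hydrogen, because the other hydroxyl is flanked by the geranyl chain and held in the stronger hydrogen bond to the carbonyl, the same site preference known for alkylation of 3-alkyl-2,4,6-trihydroxyacetophenones.

Step 6
Reactants: 8 1-{2-[3-(tert-butyldimethylsilyloxy)-4-methoxybenzyloxy]-5-geranyl-6-hydroxy-4-(triisopropylsilyloxy)phenyl}ethanone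
Product: 9 1-{2-[3-(tert-butyldimethylsilyloxy)-4-methoxybenzyloxy]-6-(tert-butyldimethylsilyloxy)-5-geranyl-4-(triisopropylsilyloxy)phenyl}ethanone
Conditions: TBSOTf (1.3 equiv), 2,6-lutidine (2 equiv), CH2Cl2, −78 to 0 °C
Reagents that add atoms: tert-butyldimethylsilyl trifluoromethanesulfonate, CC(C)(C)[Si](C)(C)OS(=O)(=O)C(F)(F)F
Why: The silyl triflate is reactive enough to silylate the hindered, hydrogen-bonded phenol at low temperature while 2,6-lutidine is too weak a base to drive enol silylation of the methyl ketone; this oxygen (the later O5) receives a silyl group because an alkyl or alkoxymethyl ether here would offer the carbene a competing C–H at the same distance as the benzylic one.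

Step 7
Reactants: 9 1-{2-[3-(tert-butyldimethylsilyloxy)-4-methoxybenzyloxy]-6-(tert-butyldimethylsilyloxy)-5-geranyl-4-(triisopropylsilyloxy)phenyl}ethanone
Product: 11 2-diazo-1-{2-[3-(tert-butyldimethylsilyloxy)-4-methoxybenzyloxy]-6-(tert-butyldimethylsilyloxy)-5-geranyl-4-(triisopropylsilyloxy)phenyl}ethanone, via trifluoroacetyl diketone 10 (not isolated)
Conditions: LiN(SiMe3)2 (1.1 equiv), THF, −78 °C; CF3CO2CH2CF3 (1.3 equiv), −78 °C; aq NH4Cl work-up; then p-ABSA (1.5 equiv), Et3N (1.5 equiv), H2O (1 equiv), MeCN, rt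
Reagents that add atoms: 4-acetamidobenzenesulfonyl azide (p-ABSA), CC(=O)Nc1ccc(cc1)S(=O)(=O)N=[N+]=[N-] (the N2 unit of 11); 2,2,2-trifluoroethyl trifluoroacetate, FC(F)(F)COC(=O)C(F)(F)F (the CF3CO group of 10, lost again on the way to 11)
Why: Detrifluoroacetylative diazo transfer, in which the kinetic lithium enolate of the methyl ketone is C-acylated to the activated diketone 10, whose acidic methylene accepts N2 from the sulfonyl azide with loss of the trifluoroacetyl group to the sulfonamide; this avoids diazomethane and the activation of a doubly ortho-substituted benzoic acid, and the enolate is kept at −78 °C so that the neighbouring aryl silyl ether should not migrate.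

Step 8
Reactants: 11 2-diazo-1-{2-[3-(tert-butyldimethylsilyloxy)-4-methoxybenzyloxy]-6-(tert-butyldimethylsilyloxy)-5-geranyl-4-(triisopropylsilyloxy)phenyl}ethanone
Product: 12 (2S)-5-(tert-butyldimethylsilyloxy)-2-[3-(tert-butyldimethylsilyloxy)-4-methoxyphenyl]-6-geranyl-7-(triisopropylsilyloxy)chroman-4-one
Conditions: Rh2(PTTL)4 [dirhodium tetrakis(N-phthaloyl-tert-leucinate), divalent rhodium] (2 mol %, the antipode that furnishes 12), CH2Cl2, 0 °C, slow addition of 11 at high dilution
Reagents that add atoms: none
Why: Loss of N2 from 11 at the dirhodium core gives an electrophilic rhodium carbene at C3, which takes up one benzylic C–H of the O1–CH2–ring B unit in a concerted, hydride-transfer-like three-centre insertion that forms the C2–C3 bond. The closest known reaction type is the chiral dirhodium carboxylate-catalysed intramolecular C–H insertion of ortho-alkoxyaryl diazomethyl ketones to 2-substituted chroman-4-ones. Ring C closes by 1,6-insertion through a six-membered cyclic transition state whose members C3, C4, C4a, C8a, O1 and C2 become the ring atoms. The new C2 stereocentre is set by the catalyst alone, the chiral pocket built by the four N-phthaloyl-tert-leucinate ligands deciding which of the two enantiotopic benzylic hydrogens reaches the carbene, since the substrate has no other stereocentre. The step needs insertion to outrun oxonium ylide formation at O1 and cyclopropanation of the geranyl alkenes; the substrate secures this because the target C–H is activated twice (next to O1 and para to the ring B methoxy group), the O1 lone pairs are delocalised into the acyl-bearing ring A, the silyl ethers at O5 and O7 offer no activated C–H within reach, and the nearest alkene could only be reached through a seven-membered ring. Slow addition at low concentration should suppress carbene dimerisation.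

Step 9
Reactants: 12 (2S)-5-(tert-butyldimethylsilyloxy)-2-[3-(tert-butyldimethylsilyloxy)-4-methoxyphenyl]-6-geranyl-7-(triisopropylsilyloxy)chroman-4-one
Product: 13 (2S)-6-geranyl-5,7-dihydroxy-2-(3-hydroxy-4-methoxyphenyl)chroman-4-one (CNP0264411.1)
Conditions: Bu4NF/AcOH (1:1, 4 equiv), THF, 0 °C to rt
Reagents that add atoms: none
Why: Fluoride desilylation cleaves the three aryl silyl ethers through Si–F bond formation, and the acetic acid buffer protonates the phenoxides at once, so that base-induced ring opening to the chalcone (which would racemise C2) and acid-induced cyclisation of the geranyl chain should both be avoided.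

Compound list
1 | isovanillin (3-hydroxy-4-methoxybenzaldehyde) | COc1ccc(C=O)cc1O | starting material
2 | 3-(tert-butyldimethylsilyloxy)-4-methoxybenzaldehyde | COc1ccc(C=O)cc1O[Si](C)(C)C(C)(C)C | intermediate
3 | [3-(tert-butyldimethylsilyloxy)-4-methoxyphenyl]methanol | COc1ccc(CO)cc1O[Si](C)(C)C(C)(C)C | intermediate
4 | 2',4',6'-trihydroxyacetophenone | CC(=O)c1c(O)cc(O)cc1O | starting material
5 | geranyl bromide | CC(C)=CCC/C(C)=C/CBr | starting material
6 | 3'-geranyl-2',4',6'-trihydroxyacetophenone | CC(=O)c1c(O)cc(O)c(C/C=C(\C)CCC=C(C)C)c1O | intermediate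
7 | 1-{3-geranyl-2,6-dihydroxy-4-(triisopropylsilyloxy)phenyl}ethanone | CC(=O)c1c(O)cc(O[Si](C(C)C)(C(C)C)C(C)C)c(C/C=C(\C)CCC=C(C)C)c1O | intermediate
8 | 1-{2-[3-(tert-butyldimethylsilyloxy)-4-methoxybenzyloxy]-5-geranyl-6-hydroxy-4-(triisopropylsilyloxy)phenyl}ethanone | CC(=O)c1c(OCc2ccc(OC)c(O[Si](C)(C)C(C)(C)C)c2)cc(O[Si](C(C)C)(C(C)C)C(C)C)c(C/C=C(\C)CCC=C(C)C)c1O | intermediate
9 | 1-{2-[3-(tert-butyldimethylsilyloxy)-4-methoxybenzyloxy]-6-(tert-butyldimethylsilyloxy)-5-geranyl-4-(triisopropylsilyloxy)phenyl}ethanone | CC(=O)c1c(OCc2ccc(OC)c(O[Si](C)(C)C(C)(C)C)c2)cc(O[Si](C(C)C)(C(C)C)C(C)C)c(C/C=C(\C)CCC=C(C)C)c1O[Si](C)(C)C(C)(C)C | intermediate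
10 | 4,4,4-trifluoro-1-{2-[3-(tert-butyldimethylsilyloxy)-4-methoxybenzyloxy]-6-(tert-butyldimethylsilyloxy)-5-geranyl-4-(triisopropylsilyloxy)phenyl}butane-1,3-dione | FC(F)(F)C(=O)CC(=O)c1c(OCc2ccc(OC)c(O[Si](C)(C)C(C)(C)C)c2)cc(O[Si](C(C)C)(C(C)C)C(C)C)c(C/C=C(\C)CCC=C(C)C)c1O[Si](C)(C)C(C)(C)C | intermediate
11 | 2-diazo-1-{2-[3-(tert-butyldimethylsilyloxy)-4-methoxybenzyloxy]-6-(tert-butyldimethylsilyloxy)-5-geranyl-4-(triisopropylsilyloxy)phenyl}ethanone | [N-]=[N+]=CC(=O)c1c(OCc2ccc(OC)c(O[Si](C)(C)C(C)(C)C)c2)cc(O[Si](C(C)C)(C(C)C)C(C)C)c(C/C=C(\C)CCC=C(C)C)c1O[Si](C)(C)C(C)(C)C | intermediate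
12 | (2S)-5-(tert-butyldimethylsilyloxy)-2-[3-(tert-butyldimethylsilyloxy)-4-methoxyphenyl]-6-geranyl-7-(triisopropylsilyloxy)chroman-4-one | COc1ccc([C@@H]2CC(=O)c3c(cc(O[Si](C(C)C)(C(C)C)C(C)C)c(C/C=C(\C)CCC=C(C)C)c3O[Si](C)(C)C(C)(C)C)O2)cc1O[Si](C)(C)C(C)(C)C | intermediate
13 | (2S)-6-geranyl-5,7-dihydroxy-2-(3-hydroxy-4-methoxyphenyl)chroman-4-one | COc1ccc([C@@H]2CC(=O)c3c(cc(O)c(C/C=C(\C)CCC=C(C)C)c3O)O2)cc1O | target

Total step count: 9. Longest linear sequence: 7 steps (steps 3 to 9, from 4); the ring B alcohol 3 is made in 2 steps and joins at step 5.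

Steps most likely to fail

Step 8. The carbene may be captured by the lone pair of O1, the oxonium ylide then undergoing a 1,2-benzyl shift. It may also add to the nearer geranyl alkene, or the two benzylic hydrogens may be poorly discriminated. The fallback closes ring C through the O1–C2 bond by condensation and oxa-Michael addition, followed by resolution. It sets out from 7. Allyl bromide and K2CO3 in acetone should etherify the less hindered hydroxyl to give 1-{2-(allyloxy)-5-geranyl-6-hydroxy-4-(triisopropylsilyloxy)phenyl}ethanone F1. TBSOTf and 2,6-lutidine then cap the remaining phenol to give 1-{2-(allyloxy)-6-(tert-butyldimethylsilyloxy)-5-geranyl-4-(triisopropylsilyloxy)phenyl}ethanone F2. Pd(PPh3)4 (zerovalent palladium) with morpholine removes the allyl group to give 1-{2-(tert-butyldimethylsilyloxy)-3-geranyl-6-hydroxy-4-(triisopropylsilyloxy)phenyl}ethanone F3. Pyrrolidine-mediated aldol condensation of F3 with aldehyde 2 in toluene gives the 2'-hydroxychalcone F4, which should close in the same pot by oxa-Michael addition to the racemic silyl-protected flavanone F5. Preparative HPLC on a chiral stationary phase separates 12 from its (2R)-enantiomer F6, and the route is rejoined at 12.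

Step 7. After enolisation the silyl group on the neighbouring aryl oxygen may migrate to the enolate oxygen, or the twisted, hindered enolate may be acylated on oxygen, so that no activated diketone reaches the diazo transfer. The fallback introduces the diazo group by substitution at a bromomethyl ketone instead. It sets out from 9. Soft enolisation with TMSOTf and Et3N in CH2Cl2 at 0 °C involves no anionic oxygen, so no silyl shift is possible, and should give the trimethylsilyl enol ether F7. NBS in THF at −78 °C converts it to the bromomethyl ketone F8; the enol ether should react far faster than the trisubstituted alkenes at this temperature. N,N'-Ditosylhydrazine and DBU in THF at 0 °C then turn F8 into 11 by N-alkylation and loss of two sulfinates, where the route is rejoined.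

Step 5. The hydrogen-bonded phenol may react too slowly with the Mitsunobu betaine, so that the electron-rich benzylic oxyphosphonium ion is consumed by the reduced azodicarboxylate, or etherification may spread to both ortho hydroxyls. The fallback is a Williamson alkylation with a preformed benzylic halide, in which the site is decided by the acidity of the mono-phenoxide. It sets out from 3 and 7. CBr4 and PPh3 in CH2Cl2 at 0 °C convert 3 into 3-(tert-butyldimethylsilyloxy)-4-methoxybenzyl bromide F9, which is used at once. With 7 and K2CO3 (1.1 equiv) in acetone at rt, F9 should alkylate the more acidic, less hindered hydroxyl to give 8, where the route is rejoined.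

Further compounds
F1 | step 8 | 1-{2-(allyloxy)-5-geranyl-6-hydroxy-4-(triisopropylsilyloxy)phenyl}ethanone | CC(=O)c1c(OCC=C)cc(O[Si](C(C)C)(C(C)C)C(C)C)c(C/C=C(\C)CCC=C(C)C)c1O
F2 | step 8 | 1-{2-(allyloxy)-6-(tert-butyldimethylsilyloxy)-5-geranyl-4-(triisopropylsilyloxy)phenyl}ethanone | CC(=O)c1c(OCC=C)cc(O[Si](C(C)C)(C(C)C)C(C)C)c(C/C=C(\C)CCC=C(C)C)c1O[Si](C)(C)C(C)(C)C
F3 | step 8 | 1-{2-(tert-butyldimethylsilyloxy)-3-geranyl-6-hydroxy-4-(triisopropylsilyloxy)phenyl}ethanone | CC(=O)c1c(O)cc(O[Si](C(C)C)(C(C)C)C(C)C)c(C/C=C(\C)CCC=C(C)C)c1O[Si](C)(C)C(C)(C)C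
F4 | step 8 | (E)-1-{2-(tert-butyldimethylsilyloxy)-3-geranyl-6-hydroxy-4-(triisopropylsilyloxy)phenyl}-3-[3-(tert-butyldimethylsilyloxy)-4-methoxyphenyl]prop-2-en-1-one | COc1ccc(/C=C/C(=O)c2c(O)cc(O[Si](C(C)C)(C(C)C)C(C)C)c(C/C=C(\C)CCC=C(C)C)c2O[Si](C)(C)C(C)(C)C)cc1O[Si](C)(C)C(C)(C)C
F5 | step 8 | racemic 5-(tert-butyldimethylsilyloxy)-2-[3-(tert-butyldimethylsilyloxy)-4-methoxyphenyl]-6-geranyl-7-(triisopropylsilyloxy)chroman-4-one | COc1ccc(C2CC(=O)c3c(cc(O[Si](C(C)C)(C(C)C)C(C)C)c(C/C=C(\C)CCC=C(C)C)c3O[Si](C)(C)C(C)(C)C)O2)cc1O[Si](C)(C)C(C)(C)C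
F6 | step 8 | (2R)-5-(tert-butyldimethylsilyloxy)-2-[3-(tert-butyldimethylsilyloxy)-4-methoxyphenyl]-6-geranyl-7-(triisopropylsilyloxy)chroman-4-one | COc1ccc([C@H]2CC(=O)c3c(cc(O[Si](C(C)C)(C(C)C)C(C)C)c(C/C=C(\C)CCC=C(C)C)c3O[Si](C)(C)C(C)(C)C)O2)cc1O[Si](C)(C)C(C)(C)C
F7 | step 7 | {1-{2-[3-(tert-butyldimethylsilyloxy)-4-methoxybenzyloxy]-6-(tert-butyldimethylsilyloxy)-5-geranyl-4-(triisopropylsilyloxy)phenyl}ethenyloxy}trimethylsilane | C=C(O[Si](C)(C)C)c1c(OCc2ccc(OC)c(O[Si](C)(C)C(C)(C)C)c2)cc(O[Si](C(C)C)(C(C)C)C(C)C)c(C/C=C(\C)CCC=C(C)C)c1O[Si](C)(C)C(C)(C)C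
F8 | step 7 | 2-bromo-1-{2-[3-(tert-butyldimethylsilyloxy)-4-methoxybenzyloxy]-6-(tert-butyldimethylsilyloxy)-5-geranyl-4-(triisopropylsilyloxy)phenyl}ethanone | BrCC(=O)c1c(OCc2ccc(OC)c(O[Si](C)(C)C(C)(C)C)c2)cc(O[Si](C(C)C)(C(C)C)C(C)C)c(C/C=C(\C)CCC=C(C)C)c1O[Si](C)(C)C(C)(C)C
F9 | step 5 | 3-(tert-butyldimethylsilyloxy)-4-methoxybenzyl bromide | COc1ccc(CBr)cc1O[Si](C)(C)C(C)(C)C
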